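**Retrosynthetic overview**
- Feature: in the 1,2-dioxane ring (O1–O2–C3–C4–C5–C6) the C5 methylene lies between the fully substituted C4 and C6. C4–C5 is the one ring C–C bond that can be drawn as an alkene between a vinyl group on C6 and an isopropenyl group on C3 that are held together only by the O–O bond.
- Lactone: the C4–O bond is cut back to a C3 acetic acid arm and a C4=C5 alkene (iodolactonisation, then C5–I to C5–H).
- Dioxine: C4=C5 is cut by ring-closing metathesis across the peroxide bridge of an acyclic sec,tert-dialkyl peroxide diene.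
- Peroxide: C3–O comes from SN2 of the C6 hydroperoxide on an (R)-allylic mesylate (inversion), and C6–O from perhydrolysis of a Sharpless epoxy alcohol at its tertiary carbon (inversion). The hydroperoxide is alkylated before the diol is cut down to the C6 vinyl group, so that no free OOH group meets periodate, an α-peroxy aldehyde or a phosphorus ylide.
- Ring order: 3,6-dihydro-1,2-dioxine first (step 15), γ-lactone second (step 18).

Key step: step 15

Assumption: plakortolide numbering is used (C1 lactone carbonyl, C3 and C6 the peroxide carbons, C4 the carbon bearing the lactone oxygen); the target SMILES reads as (3S,4S,6S), and 12-phenyldodecanoic acid is taken as purchasable.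

**Route**

Step 1
Reactants: 1 12-phenyldodecanoic acid
Product: 2 12-phenyldodecan-1-ol
Conditions: LiAlH4, THF, 0 °C → reflux; Fieser work-up
Reagents that add atoms: none
Why: Hydride reduction of a carboxylic acid to the primary alcohol with LiAlH4 is routine and nothing else in the molecule is reducible.

Step 2
Reactants: 2 12-phenyldodecan-1-ol
Product: 3 (12-bromododecyl)benzene
Conditions: CBr4, PPh3, CH2Cl2, 0 °C → rt
Reagents that add atoms: carbon tetrabromide, BrC(Br)(Br)Br
Why: Appel bromination of an unhindered primary alcohol proceeds by SN2 on the alkoxyphosphonium salt.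

Step 3
Reactants: 3 (12-bromododecyl)benzene
Product: 4 14-phenyltetradec-1-yne
Conditions: lithium acetylide·ethylenediamine, DMSO, 0 °C → rt
Reagents that add atoms: lithium acetylide (ethylenediamine complex), [Li]C#C
Why: SN2 alkylation of lithium acetylide by a primary bromide in DMSO is a standard route to terminal alkynes.

Step 4
Reactants: 4 14-phenyltetradec-1-yne
Product: 7 (2E)-3-methyl-15-phenylpentadec-2-en-1-ol, via alkenylalane 5 (not isolated), via lithium alkenylaluminate 6 (not isolated)
Conditions: Me3Al (2 equiv), Cp2ZrCl2 (0.25 equiv), CH2Cl2, 0 °C → rt; volatiles removed; n-BuLi, THF/hexane, −78 → 0 °C; (CH2O)n, rt; aq. HCl work-up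
Reagents that add atoms: trimethylaluminium, C[Al](C)C; paraformaldehyde (as formaldehyde), C=O
Why: Negishi zirconium-catalysed carboalumination adds methyl and aluminium syn across the terminal alkyne with aluminium on the terminal carbon, and the derived aluminate is hydroxymethylated by formaldehyde with retention of geometry, which fixes the E trisubstituted alkene.

Step 5
Reactants: 7 (2E)-3-methyl-15-phenylpentadec-2-en-1-ol
Product: 8 [(2R,3R)-3-methyl-3-(12-phenyldodecyl)oxiran-2-yl]methanol
Conditions: Ti(OiPr)4 (10 mol %), D-(−)-diethyl tartrate (12 mol %), t-BuOOH, 4 Å MS, CH2Cl2, −20 °C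
Reagents that add atoms: tert-butyl hydroperoxide, CC(C)(C)OO
Why: Sharpless asymmetric epoxidation of this geraniol-type E allylic alcohol with D-(−)-tartrate should give the (2R,3R)-epoxide (the mirror image of the (2S,3S)-epoxide that geraniol gives with L-(+)-tartrate), which fixes the configuration from which C6 is derived.

Step 6
Reactants: 8 [(2R,3R)-3-methyl-3-(12-phenyldodecyl)oxiran-2-yl]methanol; 9 hydrogen peroxide
Product: 10 (2R,3S)-3-hydroperoxy-3-methyl-15-phenylpentadecane-1,2-diol
Conditions: anhydrous H2O2 in Et2O (excess), phosphomolybdic acid (cat.), Et2O, rt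
Reagents that add atoms: none
Why: Molybdenum-acid-catalysed perhydrolysis of a trisubstituted epoxide opens the C–O bond at the tertiary carbon by backside attack of H2O2, so the quaternary peroxide carbon (the future C6) is formed with inversion as 3S while C2 is untouched.

Step 7
Reactants: 11 propane-1,3-diol
Product: 12 3-[(tert-butyldimethylsilyl)oxy]propan-1-ol
Conditions: NaH (1.0 equiv), THF, rt; TBSCl (1.0 equiv)
Reagents that add atoms: tert-butyldimethylsilyl chloride, CC(C)(C)[Si](C)(C)Cl
Why: Monosilylation of a symmetrical diol through its sparingly soluble monosodium alkoxide is a standard way to the mono-TBS ether.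

Step 8
Reactants: 12 3-[(tert-butyldimethylsilyl)oxy]propan-1-ol
Product: 13 3-[(tert-butyldimethylsilyl)oxy]propanal
Conditions: TEMPO (10 mol %), PhI(OAc)2 (1.1 equiv), CH2Cl2, rt
Reagents that add atoms: none
Why: TEMPO-catalysed oxidation with PhI(OAc)2 in anhydrous CH2Cl2 stops at the aldehyde and is mild enough to avoid β-elimination of the silyloxy group.

Step 9
Reactants: 13 3-[(tert-butyldimethylsilyl)oxy]propanal; 14 isopropenylmagnesium bromide
Product: 15 rac-5-[(tert-butyldimethylsilyl)oxy]-2-methylpent-1-en-3-ol
Conditions: THF, −78 → 0 °C; aq. NH4Cl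
Reagents that add atoms: none
Why: 1,2-Addition of an alkenyl Grignard reagent to an aliphatic aldehyde gives the racemic secondary allylic alcohol, whose stereocentre is resolved in the next step.

Step 10
Reactants: 15 rac-5-[(tert-butyldimethylsilyl)oxy]-2-methylpent-1-en-3-ol
Product: 16 (3R)-5-[(tert-butyldimethylsilyl)oxy]-2-methylpent-1-en-3-ol
Conditions: Ti(OiPr)4 (1.0 equiv), L-(+)-diisopropyl tartrate (1.2 equiv), t-BuOOH (0.6 equiv), 4 Å MS, CH2Cl2, −20 °C, run past half conversion; chromatography
Reagents that add atoms: none
Why: In the Sharpless kinetic resolution with L-(+)-tartrate the (S)-enantiomer of a secondary allylic alcohol is epoxidised much faster (as with oct-1-en-3-ol), so the (R)-alcohol should be recovered in high enantiomeric purity, and 2-substituted allylic alcohols of this kind are good substrates.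

Step 11
Reactants: 16 (3R)-5-[(tert-butyldimethylsilyl)oxy]-2-methylpent-1-en-3-ol
Product: 17 (3R)-5-[(tert-butyldimethylsilyl)oxy]-2-methylpent-1-en-3-yl methanesulfonate
Conditions: Ms2O, Et3N, CH2Cl2, −30 °C; cold aqueous work-up, used at once
Reagents that add atoms: methanesulfonic anhydride, CS(=O)(=O)OS(C)(=O)=O
Why: Sulfonylation at oxygen retains the carbinol configuration, and the anhydride introduces no chloride that could turn the allylic mesylate into an allylic chloride.

Step 12
Reactants: 10 (2R,3S)-3-hydroperoxy-3-methyl-15-phenylpentadecane-1,2-diol; 17 (3R)-5-[(tert-butyldimethylsilyl)oxy]-2-methylpent-1-en-3-yl methanesulfonate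
Product: 19 (2R,3S)-3-{[(3S)-5-(tert-butyldimethylsilyloxy)-2-methylpent-1-en-3-yl]peroxy}-3-methyl-15-phenylpentadecane-1,2-diol, via caesium peroxide 18 (not isolated)
Conditions: CsOH·H2O (1.0 equiv), DMF, 0 °C; then 17 (1.3 equiv), 0 °C
Reagents that add atoms: none
Why: O-Alkylation of a caesium alkylperoxide by a sulfonate (the established SN2 route from hydroperoxides to dialkyl peroxides) takes place at the hydroperoxide, which is far more acidic than the two alcohols, and backside displacement at the activated allylic carbon turns the (R)-mesylate into the (S)-configured C3–O bond.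

Step 13
Reactants: 19 (2R,3S)-peroxy diol
Product: 20 (2S)-2-{[(3S)-5-(tert-butyldimethylsilyloxy)-2-methylpent-1-en-3-yl]peroxy}-2-methyl-14-phenyltetradecanal
Conditions: NaIO4, THF/pH 7 buffer, 0 °C → rt; used crude
Reagents that add atoms: none
Why: Periodate glycol cleavage (Malaprade) is specific for the vicinal diol and leaves the dialkyl peroxide, the isopropenyl group and the silyl ether untouched, the aldehyde carbon being the future C5.

Step 14
Reactants: 20 (2S)-α-peroxy aldehyde
Product: 21 tert-butyldimethyl{[(3S)-4-methyl-3-{[(3S)-3-methyl-15-phenylpentadec-1-en-3-yl]peroxy}pent-4-en-1-yl]oxy}silane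
Conditions: Ph3PCH3Br, KHMDS, THF, 0 °C; then 20, −78 → 0 °C
Reagents that add atoms: methyltriphenylphosphonium bromide, C[P+](c1ccccc1)(c1ccccc1)c1ccccc1.[Br-]
Why: Wittig methylenation of a non-enolisable aldehyde is fast at low temperature, and dialkyl peroxides are known to survive unstabilised ylides in olefinations of α-peroxy aldehydes.

Step 15
Reactants: 21 acyclic dialkyl peroxide diene
Product: 22 (3S,6S)-3-[2-(tert-butyldimethylsilyloxy)ethyl]-4,6-dimethyl-6-(12-phenyldodecyl)-3,6-dihydro-1,2-dioxine
Conditions: Hoveyda–Grubbs II (10 mol %, in portions), 1,4-benzoquinone (20 mol %), CH2Cl2 (3 mM), 40 °C, argon sparge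
Reagents that add atoms: none
Why: Olefin metathesis by the Chauvin mechanism: the ruthenium carbene exchanges onto the monosubstituted vinyl group at C6, the C5 alkylidene adds intramolecularly to the 1,1-disubstituted isopropenyl group on C3, and cycloreversion of the ruthenacyclobutane releases the C4=C5 bond while ethylene is swept out. The closest known reaction type is ring-closing metathesis of vinyl/isopropenyl dienes to six-membered cyclic ethers with a trisubstituted alkene, together with ruthenium-catalysed ring-closing and cross metathesis of alkenes that carry dialkyl peroxides. The one ring formed is the six-membered 3,6-dihydro-1,2-dioxine, closed at C4–C5 with the O–O bond inside the ring as the tether, and the ring size forces the Z alkene. No stereocentre is made: C6 (S, from step 6) and C3 (S, from step 12) are carried through unchanged. The step needs ring closure to beat dimerisation and needs the carbene to leave the O–O bond alone; high dilution, the fully substituted C6 and the gauche C–O–O–C torsion of a peroxide favour closure, while a dialkyl peroxide is a poor ligand and a poor oxidant for the Ru(II) carbene. Benzoquinone is added to suppress Ru–H isomerisation of the isopropenyl group.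

Step 16
Reactants: 22 silyl ether dioxine
Product: 23 2-[(3S,6S)-4,6-dimethyl-6-(12-phenyldodecyl)-3,6-dihydro-1,2-dioxin-3-yl]ethan-1-ol
Conditions: HF·pyridine, pyridine, THF, 0 °C → rt
Reagents that add atoms: none
Why: Buffered HF cleaves the primary TBS ether without the basic fluoride (TBAF) that could start a Kornblum–DeLaMare fragmentation at the C3–H of the dihydrodioxine.

Step 17
Reactants: 23 dioxinylethanol
Product: 25 2-[(3S,6S)-4,6-dimethyl-6-(12-phenyldodecyl)-3,6-dihydro-1,2-dioxin-3-yl]acetic acid, via aldehyde 24 (not isolated)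
Conditions: TEMPO (0.2 equiv), PhI(OAc)2 (2.5 equiv), MeCN/H2O 1:1, rt
Reagents that add atoms: water, O
Why: TEMPO/PhI(OAc)2 in aqueous acetonitrile oxidises a primary alcohol through the aldehyde hydrate to the acid under near-neutral conditions that spare the trisubstituted alkene and the peroxide and do not promote β-elimination of the peroxide from the aldehyde.

Step 18
Reactants: 25 dioxinylacetic acid
Product: 26 (3S,4R,5S,6S)-5-iodoplakortolide L (cis-fused iodolactone, iodine on C5 trans to the lactone oxygen on C4)
Conditions: I2, KI, NaHCO3, THF/H2O, 0 °C, dark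
Reagents that add atoms: iodine, II
Why: In this iodolactonisation the carboxylate can reach only the tertiary alkene carbon C4 and only from the face of the C3 arm (5-exo, Markovnikov), so anti opening of the reversibly formed iodonium ion gives the cis-fused γ-lactone that sets C4, with iodine on C5 trans to the new C–O bond, a sequence with precedent on 3,6-dihydro-1,2-dioxin-3-ylacetic acids.

Step 19
Reactants: 26 iodolactone
Product: 27 plakortolide L
Conditions: n-Bu3SnH (3 equiv, ≥0.3 M), Et3B (0.2 equiv)/air, toluene, 0 °C → rt
Reagents that add atoms: none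
Why: Radical chain dehalogenation with tin hydride replaces iodine by hydrogen at C5 (which then is no longer a stereocentre), and a high stannane concentration at low temperature lets hydrogen transfer outrun attack of the C5 radical on the ring O–O bond, which is poorly aligned within the six-membered ring.

**Compound list**
1 | 12-phenyldodecanoic acid | OC(=O)CCCCCCCCCCCc1ccccc1 | starting material
2 | 12-phenyldodecan-1-ol | OCCCCCCCCCCCCc1ccccc1 | intermediate
3 | (12-bromododecyl)benzene | BrCCCCCCCCCCCCc1ccccc1 | intermediate
4 | 14-phenyltetradec-1-yne | C#CCCCCCCCCCCCCc1ccccc1 | intermediate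
5 | dimethyl[(1E)-2-methyl-14-phenyltetradec-1-en-1-yl]alane | C[Al](C)/C=C(\C)CCCCCCCCCCCCc1ccccc1 | intermediate
6 | lithium butyl(dimethyl)[(1E)-2-methyl-14-phenyltetradec-1-en-1-yl]aluminate | [Li+].CCCC[Al-](C)(C)/C=C(\C)CCCCCCCCCCCCc1ccccc1 | intermediate
7 | (2E)-3-methyl-15-phenylpentadec-2-en-1-ol | OC/C=C(\C)CCCCCCCCCCCCc1ccccc1 | intermediate
8 | [(2R,3R)-3-methyl-3-(12-phenyldodecyl)oxiran-2-yl]methanol | OC[C@H]1O[C@]1(C)CCCCCCCCCCCCc2ccccc2 | intermediate
9 | hydrogen peroxide | OO | starting material
10 | (2R,3S)-3-hydroperoxy-3-methyl-15-phenylpentadecane-1,2-diol | OC[C@@H](O)[C@@](C)(OO)CCCCCCCCCCCCc1ccccc1 | intermediate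
11 | propane-1,3-diol | OCCCO | starting material
12 | 3-[(tert-butyldimethylsilyl)oxy]propan-1-ol | OCCCO[Si](C)(C)C(C)(C)C | intermediate
13 | 3-[(tert-butyldimethylsilyl)oxy]propanal | O=CCCO[Si](C)(C)C(C)(C)C | intermediate
14 | isopropenylmagnesium bromide | C=C(C)[Mg]Br | starting material
15 | rac-5-[(tert-butyldimethylsilyl)oxy]-2-methylpent-1-en-3-ol | C=C(C)C(O)CCO[Si](C)(C)C(C)(C)C | intermediate
16 | (3R)-5-[(tert-butyldimethylsilyl)oxy]-2-methylpent-1-en-3-ol | C=C(C)[C@H](O)CCO[Si](C)(C)C(C)(C)C | intermediate
17 | (3R)-5-[(tert-butyldimethylsilyl)oxy]-2-methylpent-1-en-3-yl methanesulfonate | C=C(C)[C@H](OS(C)(=O)=O)CCO[Si](C)(C)C(C)(C)C | intermediate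
18 | caesium (2R,3S)-1,2-dihydroxy-3-methyl-15-phenylpentadecan-3-yl peroxide | OC[C@@H](O)[C@@](C)(O[O-])CCCCCCCCCCCCc1ccccc1.[Cs+] | intermediate
19 | (2R,3S)-3-{[(3S)-5-(tert-butyldimethylsilyloxy)-2-methylpent-1-en-3-yl]peroxy}-3-methyl-15-phenylpentadecane-1,2-diol | OC[C@@H](O)[C@](C)(CCCCCCCCCCCCc1ccccc1)OO[C@@H](CCO[Si](C)(C)C(C)(C)C)C(C)=C | intermediate
20 | (2S)-2-{[(3S)-5-(tert-butyldimethylsilyloxy)-2-methylpent-1-en-3-yl]peroxy}-2-methyl-14-phenyltetradecanal | O=C[C@](C)(CCCCCCCCCCCCc1ccccc1)OO[C@@H](CCO[Si](C)(C)C(C)(C)C)C(C)=C | intermediate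
21 | tert-butyldimethyl{[(3S)-4-methyl-3-{[(3S)-3-methyl-15-phenylpentadec-1-en-3-yl]peroxy}pent-4-en-1-yl]oxy}silane | C=C[C@](C)(CCCCCCCCCCCCc1ccccc1)OO[C@@H](CCO[Si](C)(C)C(C)(C)C)C(C)=C | intermediate
22 | (3S,6S)-3-[2-(tert-butyldimethylsilyloxy)ethyl]-4,6-dimethyl-6-(12-phenyldodecyl)-3,6-dihydro-1,2-dioxine | C[C@]1(CCCCCCCCCCCCc2ccccc2)C=C(C)[C@H](CCO[Si](C)(C)C(C)(C)C)OO1 | intermediate
23 | 2-[(3S,6S)-4,6-dimethyl-6-(12-phenyldodecyl)-3,6-dihydro-1,2-dioxin-3-yl]ethan-1-ol | C[C@]1(CCCCCCCCCCCCc2ccccc2)C=C(C)[C@H](CCO)OO1 | intermediate
24 | 2-[(3S,6S)-4,6-dimethyl-6-(12-phenyldodecyl)-3,6-dihydro-1,2-dioxin-3-yl]acetaldehyde | C[C@]1(CCCCCCCCCCCCc2ccccc2)C=C(C)[C@H](CC=O)OO1 | intermediate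
25 | 2-[(3S,6S)-4,6-dimethyl-6-(12-phenyldodecyl)-3,6-dihydro-1,2-dioxin-3-yl]acetic acid | C[C@]1(CCCCCCCCCCCCc2ccccc2)C=C(C)[C@H](CC(=O)O)OO1 | intermediate
26 | (3S,4R,5S,6S)-5-iodoplakortolide L | C[C@]1(CCCCCCCCCCCCc2ccccc2)[C@@H](I)[C@]2(C)OC(=O)C[C@@H]2OO1 | intermediate
27 | plakortolide L, (3S,4S,6S) | C[C@]1(CCCCCCCCCCCCc2ccccc2)C[C@]2(C)OC(=O)C[C@@H]2OO1 | target

**Step count**
Total: 19 steps. Longest linear sequence: 14 steps (steps 1–6 and 12–19, from 1); the second branch (steps 7–11, from 11) joins at step 12.

**Steps most likely to fail**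

Step 15 (ring-closing metathesis). The carbene may load too slowly at the C6 vinyl group, which sits on a quaternary carbon next to the peroxide. Catalyst decay (possibly by slow cleavage of the O–O bond) and intermolecular metathesis could then outrun closure onto the 1,1-disubstituted alkene. The fallback is a relay ring-closing metathesis that brings the carbene to C5 intramolecularly. It sets out from aldehyde 20: Wittig reaction with the ylide from hex-5-enyltriphenylphosphonium bromide and KHMDS should give the (Z)-hepta-1,6-dienyl relay triene F1. The catalyst then loads at the unhindered terminal alkene, expels cyclopentene to place ruthenium on C5, and closes onto the isopropenyl group. This comes back to the route at dioxine 22.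

Step 12 (peroxide alkylation). The hindered tertiary peroxide anion may attack the allylic system at its terminal CH2 (SN2′) or act as a base (E2 to a diene), and the mesylate may ionise with loss of configuration. The fallback reverses the roles of the two fragments. It sets out from mesylate 17: displacement with a large excess of H2O2 and KOH in MeOH/THF at 0 °C (the classical sulfonate-to-hydroperoxide inversion with a small nucleophile) should give (3S)-5-(tert-butyldimethylsilyloxy)-2-methylpent-1-en-3-yl hydroperoxide F2. F2, used in excess, then opens epoxy alcohol 8 at its tertiary carbon under phosphomolybdic acid catalysis with inversion, as in step 6. This comes back to the route at peroxy diol 19 and bypasses 10.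

Step 19 (radical deiodination). The C5 radical may attack the neighbouring O–O bond (intramolecular homolytic substitution to an epoxide and an alkoxyl radical) faster than it takes up hydrogen, or stannyl radicals may reduce the peroxide. The fallback avoids radicals and the iodide altogether. It sets out from acid 25: Brønsted-acid-catalysed hydrolactonisation (TfOH cat., CH2Cl2, −20 °C) protonates C5 and lets the tethered acid capture the tertiary C4 cation from the face of the C3 arm. This gives the cis-fused lactone directly and comes back to the route at 27; it makes no new compound (F0).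

**Further compounds**
F1 | step 15 | tert-butyldimethyl{[(3S)-4-methyl-3-{[(6Z,8S)-8-methyl-20-phenylicosa-1,6-dien-8-yl]peroxy}pent-4-en-1-yl]oxy}silane (relay triene) | C=CCCC/C=C\[C@](C)(CCCCCCCCCCCCc1ccccc1)OO[C@@H](CCO[Si](C)(C)C(C)(C)C)C(C)=C
F2 | step 12 | (3S)-5-(tert-butyldimethylsilyloxy)-2-methylpent-1-en-3-yl hydroperoxide | C=C(C)[C@@H](OO)CCO[Si](C)(C)C(C)(C)C
F0 | step 19 | none | none
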